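**Plan**

1. Retrosynthesis: cut the malonate C15–O bond (acylation of ent-copalol), then C13=C14 (Horner–Wadsworth–Emmons) and C8=C17 (methylenation) back to a trans-decalin 8,13-diketone. Open ring A at C2–C3 (ring-closing metathesis, then hydrogenation). Cut C9–C11 (Michael addition to but-3-en-2-one) and C10–C1 (conjugate allylation). Open ring B at C9=C10 (aldol condensation) and C5–C6 (Michael addition of 3,3-dimethylpent-4-enal to but-3-en-2-one).
2. Forward order: ring B first (steps 2–3), then the C10 methyl, the C10 allyl arm and the C9 chain; ring A is closed onto the finished ring B (step 7); the side chain, exocyclic methylene and malonate follow.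
3. Enabling feature: ring A has no functional group, and its C2–C3 bond joins two CH2 groups between the quaternary carbons C4 and C10, away from the stereocentres C5, C9 and C10. A ring-B ketone with CH2–CH=CH2 on C10 and CMe2–CH=CH2 on C5, trans on adjacent ring carbons, is therefore a 1,7-diene set up to close ring A as the trans-decalin; the C2=C3 unsaturation is removed in step 8.
4. Stereochemistry: C5 from the enamine-catalysed Michael addition; C10 from two conjugate additions anti to the C5 substituent (methyl first, allyl after re-oxidation); C9 by equilibration next to the C8 ketone in the rigid decalin; 13E from the Horner–Wadsworth–Emmons step.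

Key step: step 7

Remark: positions are named with labdane numbering (C1–C20); the target is the ent-labdane with 5R,9R,10R configuration and a 13E double bond.

**Route**

Step 1
Reactants: 1 methyl 3,3-dimethylpent-4-enoate
Product: 2 3,3-dimethylpent-4-enal
Conditions: i-Bu2AlH (1.05 equiv), CH2Cl2, −78 °C
Reagents that add atoms: none
Why: Partial ester reduction by a dialkylaluminium hydride should stop at the aldehyde at −78 °C, because the aluminium hemiacetal next to the quaternary carbon survives until work-up.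

Step 2
Reactants: 2 3,3-dimethylpent-4-enal; 3 but-3-en-2-one
Product: 4 (R)-2-(2-methylbut-3-en-2-yl)-5-oxohexanal
Conditions: (R)-2-[diphenyl(trimethylsilyloxy)methyl]pyrrolidine (10 mol %), ethyl 3,4-dihydroxybenzoate (20 mol %), neat, 4 °C
Reagents that add atoms: none
Why: Enamine-catalysed asymmetric Michael addition of an aldehyde to a vinyl ketone, in which the E-enamine is attacked on the face away from the CPh2OSiMe3 group, so the R-configured catalyst should set C5 as R while the catechol co-catalyst activates the enone.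

Step 3
Reactants: 4 (R)-2-(2-methylbut-3-en-2-yl)-5-oxohexanal
Product: 5 (S)-4-(2-methylbut-3-en-2-yl)cyclohex-2-en-1-one
Conditions: LiOH (0.2 equiv), i-PrOH, 25 °C
Reagents that add atoms: none
Why: Intramolecular aldol condensation of the methyl ketone onto the aldehyde closes ring B as the six-membered enone, the only strain-free mode, under base mild enough to spare the C5 stereocentre.

Step 4
Reactants: 5 (S)-4-(2-methylbut-3-en-2-yl)cyclohex-2-en-1-one
Product: 7 (S)-3-methyl-4-(2-methylbut-3-en-2-yl)cyclohex-2-en-1-one, via lithium enolate 6 (not isolated)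
Conditions: Me2CuLi, Et2O, −78 °C; then N-tert-butylbenzenesulfinimidoyl chloride, THF, −78 °C
Reagents that add atoms: lithium dimethylcuprate (Me2CuLi), [Li+].C[Cu-]C
Why: Cuprate conjugate addition anti to the C5 substituent, followed by Mukaiyama dehydrogenation of the regiodefined enolate (sulfenylation at C9, syn-elimination with the C10 hydrogen), should return the enone with the C10 methyl in place, the temporary C10 stereocentre being erased.

Step 5
Reactants: 7 (S)-3-methyl-4-(2-methylbut-3-en-2-yl)cyclohex-2-en-1-one; 8 allylmagnesium bromide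
Product: 9 trimethyl{[(3R,4R)-3-methyl-4-(2-methylbut-3-en-2-yl)-3-(prop-2-en-1-yl)cyclohex-1-en-1-yl]oxy}silane
Conditions: CuBr·SMe2, LiCl, Me3SiCl, THF, −78 °C
Reagents that add atoms: chlorotrimethylsilane, C[Si](C)(C)Cl
Why: Me3SiCl-accelerated conjugate addition of an allylcopper reagent to a β,β-disubstituted enone, in which the tert-alkyl group on C5 (pseudoaxial through A1,2 strain with the C10 methyl) blocks one face, so allyl (C1, C2) should enter trans to it, forming the C10 quaternary centre and storing the enolate as the C8–C9 silyl enol ether.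

Step 6
Reactants: 9 trimethyl{[(3R,4R)-3-methyl-4-(2-methylbut-3-en-2-yl)-3-(prop-2-en-1-yl)cyclohex-1-en-1-yl]oxy}silane; 3 but-3-en-2-one
Product: 10 (3R,4R)-3-methyl-4-(2-methylbut-3-en-2-yl)-2-(3-oxobutyl)-3-(prop-2-en-1-yl)cyclohexan-1-one (both C9 epimers)
Conditions: BF3·OEt2, i-PrOH, CH2Cl2–MeNO2, −78 → −30 °C
Reagents that add atoms: none
Why: Mukaiyama–Michael addition of the regiodefined silyl enol ether to the Lewis-acid-activated vinyl ketone forms the C9–C11 bond at the only enol carbon; C9 is not controlled here and is corrected in step 9.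

Step 7
Reactants: 10 (3R,4R)-3-methyl-4-(2-methylbut-3-en-2-yl)-2-(3-oxobutyl)-3-(prop-2-en-1-yl)cyclohexan-1-one
Product: 11 (4aR,8aR)-5,5,8a-trimethyl-1-(3-oxobutyl)-3,4,4a,5,8,8a-hexahydronaphthalen-2(1H)-one (both C9 epimers)
Conditions: (H2IMes)(PCy3)Cl2Ru=CHPh (second-generation Grubbs catalyst, 5 mol %), CH2Cl2 (5 mM), 40 °C
Reagents that add atoms: none
Why: Ring-closing olefin metathesis by the metal carbene/metallacyclobutane mechanism: the ruthenium benzylidene initiates at the unhindered terminal alkene of the C10 allyl arm, the C2 alkylidene adds across the neopentyl vinyl group on C4, and cycloreversion forms C2=C3 and releases ethene. The closest known reaction type is closure of 1,7-dienes to cyclohexenes bearing an allylic quaternary carbon with NHC–ruthenium catalysts. Ring A closes as a six-membered carbocycle (1,7-diene to cyclohexene) fused to ring B at C5–C10. No stereocentre is created: the trans ring fusion is inherited from the trans arms on C5 and C10 set in steps 2 to 5, and both C9 epimers should cyclise. The step needs ring closure to outrun intermolecular metathesis, which the gem-dimethyl group on C4, the quaternary C10, the vicinal arms on a preformed ring and high dilution secure; it also needs no competing alkene, which is why the C9 chain still ends in a ketone here.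

Step 8
Reactants: 11 (4aR,8aR)-5,5,8a-trimethyl-1-(3-oxobutyl)-3,4,4a,5,8,8a-hexahydronaphthalen-2(1H)-one
Product: 12 (4aR,8aR)-5,5,8a-trimethyl-1-(3-oxobutyl)octahydronaphthalen-2(1H)-one (both C9 epimers)
Conditions: H2 (1 atm), Pd/C, EtOAc, 25 °C
Reagents that add atoms: none
Why: Heterogeneous hydrogenation should saturate the cis-disubstituted C2=C3 alkene, the only C=C bond present, while both ketones survive, which removes the unsaturation that served the ring closure.

Step 9
Reactants: 12 (4aR,8aR)-5,5,8a-trimethyl-1-(3-oxobutyl)octahydronaphthalen-2(1H)-one; 13 triethyl phosphonoacetate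
Product: 15 ethyl (2E)-3-methyl-5-[(1S,4aR,8aR)-5,5,8a-trimethyl-2-oxodecahydronaphthalen-1-yl]pent-2-enoate, via C9-epimeric keto ester 14 (not isolated)
Conditions: NaH, THF, 0 → 50 °C; then NaOEt (0.2 equiv), EtOH, 25 °C
Reagents that add atoms: none
Why: Horner–Wadsworth–Emmons olefination should take only the unhindered C13 methyl ketone (C8 is flanked by the substituted C9 and shielded by the axial C10 methyl) and favour the E alkene, after which ethoxide equilibrates C9 through the C8 enolate to the epimer with the side chain equatorial and 9-H anti to the C10 methyl; the minor Z ester is removed by chromatography.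

Step 10
Reactants: 15 ethyl (2E)-3-methyl-5-[(1S,4aR,8aR)-5,5,8a-trimethyl-2-oxodecahydronaphthalen-1-yl]pent-2-enoate
Product: 16 ethyl (2E)-3-methyl-5-[(1R,4aR,8aR)-5,5,8a-trimethyl-2-methylidenedecahydronaphthalen-1-yl]pent-2-enoate (ethyl ent-copalate)
Conditions: Zn, CH2Br2, TiCl4, THF–CH2Cl2, 0 → 25 °C
Reagents that add atoms: dibromomethane, BrCBr
Why: Lombardo methylenation should convert the hindered, enolisable C8 ketone into the exocyclic C8=C17 alkene under non-basic conditions that leave the C9 stereocentre and the unsaturated ester untouched.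

Step 11
Reactants: 16 ethyl ent-copalate
Product: 17 (2E)-3-methyl-5-[(1R,4aR,8aR)-5,5,8a-trimethyl-2-methylidenedecahydronaphthalen-1-yl]pent-2-en-1-ol (ent-copalol)
Conditions: i-Bu2AlH (2.5 equiv), CH2Cl2, −78 °C
Reagents that add atoms: none
Why: 1,2-Reduction of the α,β-unsaturated ester by the aluminium hydride should give the primary allylic alcohol without touching either alkene.

Step 12
Reactants: 17 ent-copalol; 18 2,2-dimethyl-1,3-dioxane-4,6-dione (Meldrum's acid)
Product: 19 3-({(2E)-3-methyl-5-[(1R,4aR,8aR)-5,5,8a-trimethyl-2-methylidenedecahydronaphthalen-1-yl]pent-2-en-1-yl}oxy)-3-oxopropanoic acid (CNP0107438.1)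
Conditions: toluene, 90 °C
Reagents that add atoms: none
Why: Alcoholysis of Meldrum's acid (acylation with loss of acetone) should give the malonic acid half ester directly, without a protecting group and under neutral conditions that spare the exocyclic alkene.

**Compound list**

1 | methyl 3,3-dimethylpent-4-enoate | C=CC(C)(C)CC(=O)OC | starting material
2 | 3,3-dimethylpent-4-enal | C=CC(C)(C)CC=O | intermediate
3 | but-3-en-2-one (methyl vinyl ketone) | C=CC(C)=O | starting material
4 | (R)-2-(2-methylbut-3-en-2-yl)-5-oxohexanal | O=C[C@@H](C(C)(C)C=C)CCC(C)=O | intermediate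
5 | (S)-4-(2-methylbut-3-en-2-yl)cyclohex-2-en-1-one | O=C1C=C[C@@H](C(C)(C)C=C)CC1 | intermediate
6 | lithium (3R,4S)-3-methyl-4-(2-methylbut-3-en-2-yl)cyclohex-1-en-1-olate (methyl trans to the C5 substituent) | [Li+].[O-]C1=C[C@H](C)[C@@H](C(C)(C)C=C)CC1 | intermediate
7 | (S)-3-methyl-4-(2-methylbut-3-en-2-yl)cyclohex-2-en-1-one | O=C1C=C(C)[C@@H](C(C)(C)C=C)CC1 | intermediate
8 | allylmagnesium bromide | C=CC[Mg]Br | starting material
9 | trimethyl{[(3R,4R)-3-methyl-4-(2-methylbut-3-en-2-yl)-3-(prop-2-en-1-yl)cyclohex-1-en-1-yl]oxy}silane (allyl trans to the C5 substituent) | C[Si](C)(C)OC1=C[C@](C)(CC=C)[C@@H](C(C)(C)C=C)CC1 | intermediate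
10 | (3R,4R)-3-methyl-4-(2-methylbut-3-en-2-yl)-2-(3-oxobutyl)-3-(prop-2-en-1-yl)cyclohexan-1-one, both epimers at ring C2 (labdane C9) | O=C1CC[C@H](C(C)(C)C=C)[C@@](C)(CC=C)C1CCC(C)=O | intermediate
11 | (4aR,8aR)-5,5,8a-trimethyl-1-(3-oxobutyl)-3,4,4a,5,8,8a-hexahydronaphthalen-2(1H)-one, both epimers at C1 (labdane C9) | O=C1CC[C@@H]2C(C)(C)C=CC[C@@]2(C)C1CCC(C)=O | intermediate
12 | (4aR,8aR)-5,5,8a-trimethyl-1-(3-oxobutyl)octahydronaphthalen-2(1H)-one, both epimers at C1 (labdane C9) | O=C1CC[C@@H]2C(C)(C)CCC[C@@]2(C)C1CCC(C)=O | intermediate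
13 | triethyl phosphonoacetate | CCOC(=O)CP(=O)(OCC)OCC | starting material
14 | ethyl (2E)-3-methyl-5-[(4aR,8aR)-5,5,8a-trimethyl-2-oxodecahydronaphthalen-1-yl]pent-2-enoate, both epimers at C1 (labdane C9) | O=C1CC[C@@H]2C(C)(C)CCC[C@@]2(C)C1CC/C(C)=C/C(=O)OCC | intermediate
15 | ethyl (2E)-3-methyl-5-[(1S,4aR,8aR)-5,5,8a-trimethyl-2-oxodecahydronaphthalen-1-yl]pent-2-enoate | O=C1CC[C@@H]2C(C)(C)CCC[C@@]2(C)[C@@H]1CC/C(C)=C/C(=O)OCC | intermediate
16 | ethyl (2E)-3-methyl-5-[(1R,4aR,8aR)-5,5,8a-trimethyl-2-methylidenedecahydronaphthalen-1-yl]pent-2-enoate (ethyl ent-copalate) | C=C1CC[C@@H]2C(C)(C)CCC[C@@]2(C)[C@@H]1CC/C(C)=C/C(=O)OCC | intermediate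
17 | (2E)-3-methyl-5-[(1R,4aR,8aR)-5,5,8a-trimethyl-2-methylidenedecahydronaphthalen-1-yl]pent-2-en-1-ol (ent-copalol) | C=C1CC[C@@H]2C(C)(C)CCC[C@@]2(C)[C@@H]1CC/C(C)=C/CO | intermediate
18 | 2,2-dimethyl-1,3-dioxane-4,6-dione (Meldrum's acid) | CC1(C)OC(=O)CC(=O)O1 | starting material
19 | 3-({(2E)-3-methyl-5-[(1R,4aR,8aR)-5,5,8a-trimethyl-2-methylidenedecahydronaphthalen-1-yl]pent-2-en-1-yl}oxy)-3-oxopropanoic acid | C=C1CC[C@@H]2C(C)(C)CCC[C@@]2(C)[C@@H]1CC/C(C)=C/COC(=O)CC(=O)O | target

**Step count and risks**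

Total steps: 12. Longest linear sequence: 12 steps (1 to 19).

Steps most likely to fail:

Step 5. Conjugate addition may lose to 1,2-addition at the carbonyl, or stall, because C10 is flanked by the tert-alkyl-bearing C5. The fallback uses the 1,2-mode on purpose. Compound 7 with CH2=CHCH2MgBr (THF, −78 °C) should give the tertiary alcohol (1S,4S)-3-methyl-4-(2-methylbut-3-en-2-yl)-1-(prop-2-en-1-yl)cyclohex-2-en-1-ol F1; this is the carbinol epimer with allyl anti to the C5 substituent, and the other epimer would be removed by chromatography. Anionic oxy-Cope rearrangement (KH, 18-crown-6, THF, 25 °C) then moves the allyl group suprafacially from C8 to C10 and gives potassium (3R,4R)-3-methyl-4-(2-methylbut-3-en-2-yl)-3-(prop-2-en-1-yl)cyclohex-1-en-1-olate F2. Silylation in the flask with Me3SiCl returns to the route at 9.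

Step 6. Bond formation at C9, next to the new quaternary carbon, may be slower than protodesilylation of the enol ether or polymerisation of the enone under the Lewis acid. The fallback replaces electrophile activation by a preformed enolate. MeLi (THF, 0 °C) cleaves 9 to lithium (3R,4R)-3-methyl-4-(2-methylbut-3-en-2-yl)-3-(prop-2-en-1-yl)cyclohex-1-en-1-olate F3. At −78 °C this adds to 3-(trimethylsilyl)but-3-en-2-one, whose α-silyl group stabilises the adduct and suppresses polymerisation, to give (3R,4R)-3-methyl-4-(2-methylbut-3-en-2-yl)-2-[3-oxo-2-(trimethylsilyl)butyl]-3-(prop-2-en-1-yl)cyclohexan-1-one F4. KF in aqueous methanol removes silicon and returns to the route at 10.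

Step 9. Discrimination between the C13 and C8 ketones may be incomplete, or the basic medium may trigger intramolecular aldol closure of the 1,5-diketone before olefination. The fallback is a protecting-group detour from 12. Ethylene glycol with pyridinium p-toluenesulfonate (benzene, reflux) should ketalise only the unhindered C13 ketone to (4aR,8aR)-5,5,8a-trimethyl-1-[2-(2-methyl-1,3-dioxolan-2-yl)ethyl]octahydronaphthalen-2(1H)-one F5. NaOMe in MeOH equilibrates C9 to the (1S,4aR,8aR) isomer of that ketal ketone F6. Ph3P=CH2 (from Ph3PCH3Br and KOtBu, toluene, 80 °C) gives 2-methyl-2-{2-[(1R,4aR,8aR)-5,5,8a-trimethyl-2-methylidenedecahydronaphthalen-1-yl]ethyl}-1,3-dioxolane F7. Aqueous AcOH–THF releases 4-[(1R,4aR,8aR)-5,5,8a-trimethyl-2-methylidenedecahydronaphthalen-1-yl]butan-2-one F8. Horner–Wadsworth–Emmons olefination of F8 with 13 (NaH, THF) rejoins the route at 16.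

**Further compounds**

F1 | step 5 | (1S,4S)-3-methyl-4-(2-methylbut-3-en-2-yl)-1-(prop-2-en-1-yl)cyclohex-2-en-1-ol | C=CC[C@]1(O)C=C(C)[C@@H](C(C)(C)C=C)CC1
F2 | step 5 | potassium (3R,4R)-3-methyl-4-(2-methylbut-3-en-2-yl)-3-(prop-2-en-1-yl)cyclohex-1-en-1-olate | [K+].[O-]C1=C[C@](C)(CC=C)[C@@H](C(C)(C)C=C)CC1
F3 | step 6 | lithium (3R,4R)-3-methyl-4-(2-methylbut-3-en-2-yl)-3-(prop-2-en-1-yl)cyclohex-1-en-1-olate | [Li+].[O-]C1=C[C@](C)(CC=C)[C@@H](C(C)(C)C=C)CC1
F4 | step 6 | (3R,4R)-3-methyl-4-(2-methylbut-3-en-2-yl)-2-[3-oxo-2-(trimethylsilyl)butyl]-3-(prop-2-en-1-yl)cyclohexan-1-one (epimers at ring C2 and at the silylated carbon) | O=C1CC[C@H](C(C)(C)C=C)[C@@](C)(CC=C)C1CC([Si](C)(C)C)C(C)=O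
F5 | step 9 | (4aR,8aR)-5,5,8a-trimethyl-1-[2-(2-methyl-1,3-dioxolan-2-yl)ethyl]octahydronaphthalen-2(1H)-one (both C1 epimers) | O=C1CC[C@@H]2C(C)(C)CCC[C@@]2(C)C1CCC3(C)OCCO3
F6 | step 9 | (1S,4aR,8aR)-5,5,8a-trimethyl-1-[2-(2-methyl-1,3-dioxolan-2-yl)ethyl]octahydronaphthalen-2(1H)-one | O=C1CC[C@@H]2C(C)(C)CCC[C@@]2(C)[C@@H]1CCC3(C)OCCO3
F7 | step 9 | 2-methyl-2-{2-[(1R,4aR,8aR)-5,5,8a-trimethyl-2-methylidenedecahydronaphthalen-1-yl]ethyl}-1,3-dioxolane | C=C1CC[C@@H]2C(C)(C)CCC[C@@]2(C)[C@@H]1CCC3(C)OCCO3
F8 | step 9 | 4-[(1R,4aR,8aR)-5,5,8a-trimethyl-2-methylidenedecahydronaphthalen-1-yl]butan-2-one | C=C1CC[C@@H]2C(C)(C)CCC[C@@]2(C)[C@@H]1CCC(C)=O
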